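# Lasiodiplactone A: a proposed synthesis through desymmetrising C–H lactonisation of an isopropyl group

## The problem

Lasiodiplactone A (30) has a fully differentiated benzene ring. In resorcylate numbering, C1 carries the lactone carbonyl, C2 the methoxy group, C3 a hydrogen, C4 an oxygen, C5 a benzylic CH2 and C6 the macrocycle chain. C1 and C6 close the twelve-membered lactone of (R)-lasiodiplodin (13). The C4 oxygen and the C5 methylene belong to a chroman that is fused through a methyl ketal carbon to a tetrahydrofuran.

There are four stereocentres. The lactone carbinol carbon (R) is remote from the others and is best taken from the chiral pool. The other three are contiguous: the ketal carbon, the ring-fusion carbon and the methyl-bearing carbon (all S). The ketal carbon needs no separate control, because a five/six bicyclic ketal closes cis and ketalisation is reversible, so the ring-fusion carbon dictates it. The ring-fusion and methyl-bearing carbons (substituents trans) must be set relative to each other and absolutely.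

Several groups limit the choice of reagents:
- The ketal is acid-labile and belongs at the end.
- The arene is electron-rich and flanked by two benzylic methylenes, so oxidants threaten it.
- A free C4 phenol next to a free side-chain acid would close to a six-membered aryl lactone.
- The C5 carbon must be introduced next to the free C3 position.

The enabling feature is that the methyl-bearing carbon carries both the ring CH3 and the ring O–CH2 and sits on the ring-fusion carbon. With the ketal carbon at the carboxylic acid oxidation level, this is a 2-(arylmethyl)-3-methylbutanoic acid whose two methyl groups are γ to the carboxyl. The O–CH2 bond can therefore be made by carboxylate-directed oxidation of one methyl of an isopropyl group.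

## Retrosynthesis

**Ketal (30 to 28).** The two C–O bonds and the C–CH3 bond at the ketal carbon are cut, giving phenol γ-lactone 28 and a methyl nucleophile. The ketal is the most acid-sensitive group and its configuration is dictated by the ring-fusion centre, so it should close last and under equilibrium. Carrying a methyl ketone through earlier steps would put an enolisable carbonyl next to the ring-fusion centre. The forward step asks for a single addition of MeLi to a γ-lactone and an acid-catalysed closure.

**Phenol protection (28 to 26).** The phenol must be masked during the oxidation and the auxiliary removal. An aryl ester would be convenient, since MeLi would remove it in the last operation. It would not survive the hydroperoxide that removes the auxiliary, and once lost, the phenol would lactonise onto the acid. A triflate is chosen instead: it withstands hydride, enolate and hydroperoxide, deactivates the arene more strongly than an ester, and is removed by hydroxide at room temperature. The price is one extra step.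

**Key disconnection (26 to 25).** The lactone O–CH2 bond is cut back to a C–H bond of an isopropyl group, giving (S)-acid 25. This removes one ring and one stereocentre, and the methyl-bearing centre then comes from an isovaleric acid unit. The neighbouring options are alkylation of a preformed enantiopure β-methyl lactone enolate, which buys that stereocentre, and hydroboration of an isopropenyl group, which needs a second diastereoselective step. The forward reaction must pick one of two diastereotopic methyl groups and must outrun oxidation of the arene and the benzylic positions.

**Side chain (25 to 18 and 21).** The bond between the α-carbon and the C5 benzylic carbon is cut, giving benzylic bromide 18 and N-isovaleryl oxazolidinone 21 by way of imide 23. Auxiliary-controlled alkylation of N-isovaleryl oxazolidinones with benzylic bromides is established. Asymmetric hydrogenation of an α-isopropyl cinnamic acid would need an olefination at a di-ortho-substituted aldehyde. The forward step needs SN2 displacement at a hindered benzylic bromide and a hydroperoxide cleavage that spares the triflate.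

**One-carbon unit at C5 (18 to 13).** The aryl–carbon bond at C5 is cut back to lasiodiplodin 13 through alcohol 17, triflate aldehyde 16 and salicylaldehyde 15. Phenol-directed formylation allows only the two ortho positions, and C5 is also para to the methoxy group. The forward step depends on this preference over C3, which lies between two oxygens.

**Macrocycle (13 to 7 and 10).** The chain C=C bond of 12 and the ester C–O bond of 11 are cut, giving acid 7 and alcohol 10. Metathesis of two remote terminal alkenes is the best-precedented closure of this ring, and one hydrogenation then saturates the alkene and frees the phenol. The Mitsunobu esterification avoids acylating with a hindered benzoate and lets the (S)-alcohol deliver the (R)-ester.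

**Fragments (7 to 1; 10 to 8 and 9).** The benzylic C–C bond of 7 is cut to the toluate 3, made from methyl orsellinate 1 via 2, and allyl bromide 4. The chelated 2-hydroxyl of 1 differentiates the two phenols without effort. Alcohol 10 comes from (S)-propylene oxide 8 and Grignard reagent 9. Imide 21 comes from auxiliary 19 and acid chloride 20.

## Roads not taken

**Alternative 1:** acylketene macrolactonisation followed by transannular aldol aromatisation.
- **Cut:** the lactone acyl–O bond and the arene bond between the ester-bearing and chain-bearing carbons.
- **Forward key step:** diketo-dioxinone A1 is heated at high dilution and loses acetone. The ketene is trapped by the remote (R)-carbinol to give the sixteen-membered triketo-lactone A2. Cs2CO3 and then HCl aromatise it to de-O-methyllasiodiplodin A3.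
- **Merits:** the hindered aryl ester is never made by esterification, the carbinol reacts with retention, and no arene protecting groups are needed. As a route to the lactone core it is at least as good as steps 1–8, and it avoids the hindered saponification and the Mitsunobu step.
- **Weak points:** A3 has both phenols free, and the one to be methylated is the chelated, less reactive one, so a protect–methylate–deprotect sequence follows. A1 needs its own multistep assembly. The C5 carbon and the three contiguous stereocentres are not addressed.
- **Comparison:** the chosen plan offers a commercial arene whose phenols differentiate themselves in two simple steps, and a back half that would be the same in either case.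

**Alternative 2:** Diels–Alder benzannulation of a twelve-membered ynolide.
- **Cut:** the two arene bonds flanking the alkyne carbons.
- **Forward key step:** ynolide A4 and bis(silyloxy)diene A5 are heated, and acid work-up gives resorcylate A6, which already carries a CH2OMe group at C5.
- **Merits:** the C5 carbon arrives with its position fixed by the polarity of the cycloaddition. This is better than the chosen plan, which relies on an ortho/para preference in a formylation.
- **Weak points:** a β-alkyl ynoate is a sluggish dienophile and a terminally substituted silyloxydiene is sensitive, so the cycloaddition is uncertain. A6 again has the wrong phenol pattern. Its benzylic methyl ether must be converted to a leaving group without touching the aryl methyl ether made later.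
- **Comparison:** the chosen plan offers a well-precedented ring closure and a fallback for the regiochemistry, and accepts that the formylation may need it.

**Alternative 3:** Ramberg–Bäcklund contraction of a thirteen-membered thia-lactone.
- **Cut:** the bond between the C6 benzylic carbon and its chain neighbour, with the macrocycle closed last.
- **Forward key step:** sulfone A7 is treated with KOH and CCl4 and loses SO2 to give styrenyl lactone A8 as an E/Z mixture, which must then be hydrogenated.
- **Merits:** thioether macrocyclisation is very reliable. All stereochemistry, including the C–H lactonisation, would be set on a simple non-macrocyclic arene, which is arguably a more forgiving substrate for the oxidation than 25.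
- **Weak points:** the arene needs three differentiated carbon substituents in a row before the ring exists. Sulfide formation, oxidation, contraction and hydrogenation take four steps where metathesis and hydrogenation take two. Hot KOH with a carbene source meets the finished lactone and an electron-rich arene.
- **Comparison:** the chosen plan is shorter, and it has the lactone ester in place as an electron-withdrawing group during the oxidation.

Key step: step 16

## Remarks before the steps

- Which ligand enantiomer is matched to the (S)-acid 25 cannot be predicted. The (S,S)-ligand is written, and the (R,R)-ligand would replace it if it proves mismatched.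
- The alkene geometry of 12 is not controlled and does not matter.
- "Lasiodiplodin-5-yl" means the lasiodiplodin skeleton attached through arene C5, the carbon between the phenolic oxygen and the macrocycle chain.

## Route

Step 1
Reactants: 1 methyl orsellinate (methyl 2,4-dihydroxy-6-methylbenzoate)
Product: 2 methyl 4-(benzyloxy)-2-hydroxy-6-methylbenzoate
Conditions: BnBr (1.05 equiv), K2CO3, acetone, reflux
Reagents that add atoms: benzyl bromide, BrCc1ccccc1
Why: Williamson etherification; the 4-hydroxyl is the more acidic and is not hydrogen-bonded to the ester carbonyl, so one equivalent of benzyl bromide should alkylate it selectively.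

Step 2
Reactants: 2 methyl 4-(benzyloxy)-2-hydroxy-6-methylbenzoate
Product: 3 methyl 4-(benzyloxy)-2-methoxy-6-methylbenzoate
Conditions: MeI, K2CO3, DMF, 50 °C
Reagents that add atoms: iodomethane, CI
Why: Williamson O-methylation of the remaining chelated phenol under more forcing conditions; no other nucleophilic site is left.

Step 3
Reactants: 3 methyl 4-(benzyloxy)-2-methoxy-6-methylbenzoate, 4 allyl bromide
Product: 6 methyl 4-(benzyloxy)-2-(but-3-en-1-yl)-6-methoxybenzoate, via benzylic organolithium 5 (not isolated)
Conditions: LiN(iPr)2 (1.2 equiv), THF, −78 °C; then allyl bromide, −78 °C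
Reagents that add atoms: none
Why: Lateral lithiation of an ortho-toluate gives the ester-stabilised benzylic anion, which allyl bromide alkylates by SN2; low temperature and the di-ortho-substituted ester suppress self-condensation.

Step 4
Reactants: 6 methyl 4-(benzyloxy)-2-(but-3-en-1-yl)-6-methoxybenzoate
Product: 7 4-(benzyloxy)-2-(but-3-en-1-yl)-6-methoxybenzoic acid
Conditions: KOH, DMSO/H2O (4:1), 90 °C; then aq. HCl
Reagents that add atoms: potassium hydroxide, [K+].[OH-]
Why: Saponification of a hindered methyl benzoate needs hot hydroxide in a dipolar solvent; the benzyl ether, aryl methyl ether and terminal alkene are inert to it.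

Step 5
Reactants: 8 (S)-propylene oxide, 9 but-3-en-1-ylmagnesium bromide
Product: 10 (S)-hept-6-en-2-ol
Conditions: CuI (10 mol %), THF, −30 to 0 °C; aq. NH4Cl
Reagents that add atoms: none
Why: Copper-catalysed epoxide opening by the Grignard reagent at the unsubstituted carbon (SN2); the stereocentre is not touched, so the (S)-epoxide gives the (S)-alcohol.

Step 6
Reactants: 7 4-(benzyloxy)-2-(but-3-en-1-yl)-6-methoxybenzoic acid, 10 (S)-hept-6-en-2-ol
Product: 11 (R)-hept-6-en-2-yl 4-(benzyloxy)-2-(but-3-en-1-yl)-6-methoxybenzoate
Conditions: PPh3, DIAD, toluene, 0 °C to rt
Reagents that add atoms: none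
Why: Mitsunobu esterification; the hindered acid acts as the nucleophile toward the alkoxyphosphonium ion, so hindrance at the carbonyl does not matter, and SN2 inversion turns the (S)-alcohol into the (R)-ester of the target.

Step 7
Reactants: 11 (R)-hept-6-en-2-yl 4-(benzyloxy)-2-(but-3-en-1-yl)-6-methoxybenzoate
Product: 12 4-O-benzyl-didehydrolasiodiplodin (twelve-membered lactone with C=C between the third and fourth chain carbons from the arene, E/Z mixture)
Conditions: second-generation Grubbs catalyst (H2IMes)(PCy3)Cl2Ru=CHPh (5 mol %), CH2Cl2 (2 mM), 40 °C
Reagents that add atoms: none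
Why: Ring-closing metathesis of two monosubstituted, non-conjugated alkenes at high dilution, driven by loss of ethene; twelve-membered benzolactones of this type close well this way.

Step 8
Reactants: 12 4-O-benzyl-didehydrolasiodiplodin
Product: 13 (R)-lasiodiplodin
Conditions: H2 (1 atm), Pd/C (10 %), EtOAc/EtOH, rt
Reagents that add atoms: none
Why: Heterogeneous hydrogenation saturates the alkene and hydrogenolyses the benzyl ether in one operation, freeing the phenol para to the ester.

Step 9
Reactants: 13 (R)-lasiodiplodin
Product: 15 5-formyllasiodiplodin (CHO on the arene carbon between the phenol and the chain), via hydroxymethyl phenol 14 (not isolated)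
Conditions: MgCl2 (3 equiv), Et3N (6 equiv), (CH2O)n (10 equiv), MeCN, reflux; aq. HCl
Reagents that add atoms: paraformaldehyde (as formaldehyde), C=O
Why: Casnati–Skattebøl ortho-formylation; the magnesium phenoxide delivers formaldehyde to an ortho carbon and a second formaldehyde oxidises the benzylic alkoxide. Of the two ortho positions, C5 is also para to the methoxy group, whereas C3 lies between two oxygens, the disfavoured site in resorcinol ethers.

Step 10
Reactants: 15 5-formyllasiodiplodin
Product: 16 5-formyllasiodiplodin 4-O-triflate
Conditions: Tf2O, pyridine, CH2Cl2, 0 °C
Reagents that add atoms: trifluoromethanesulfonic anhydride, O=S(=O)(OS(=O)(=O)C(F)(F)F)C(F)(F)F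
Why: O-sulfonylation of a phenol; the triflate is chosen because it withstands hydride, enolate and hydroperoxide and deactivates the arene for the oxidation.

Step 11
Reactants: 16 5-formyllasiodiplodin 4-O-triflate
Product: 17 5-(hydroxymethyl)lasiodiplodin 4-O-triflate
Conditions: NaBH4, THF/MeOH (10:1), −20 °C
Reagents that add atoms: none
Why: Borohydride reduction of the aryl aldehyde; a sulfonate cannot migrate to the new alkoxide as an acyl group would, and the hindered lactone is not reduced.

Step 12
Reactants: 17 5-(hydroxymethyl)lasiodiplodin 4-O-triflate
Product: 18 5-(bromomethyl)lasiodiplodin 4-O-triflate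
Conditions: CBr4, PPh3, CH2Cl2, 0 °C
Reagents that add atoms: carbon tetrabromide, BrC(Br)(Br)Br
Why: Appel bromination of a primary benzylic alcohol under neutral conditions; the triflate and the lactone are untouched.

Step 13
Reactants: 19 (S)-4-benzyloxazolidin-2-one, 20 3-methylbutanoyl chloride
Product: 21 (S)-4-benzyl-3-(3-methylbutanoyl)oxazolidin-2-one
Conditions: Et3N, DMAP (10 mol %), CH2Cl2, 0 °C to rt
Reagents that add atoms: none
Why: DMAP-catalysed N-acylation of the oxazolidinone by the acid chloride.

Step 14
Reactants: 21 (S)-4-benzyl-3-(3-methylbutanoyl)oxazolidin-2-one, 18 5-(bromomethyl)lasiodiplodin 4-O-triflate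
Product: 23 (S)-4-benzyl-3-{(S)-3-methyl-2-[(4-O-triflyl-lasiodiplodin-5-yl)methyl]butanoyl}oxazolidin-2-one, via sodium enolate 22 (not isolated)
Conditions: NaN(SiMe3)2 (1.1 equiv relative to 21), THF, −78 °C; then 18 (0.8 equiv), −78 to −20 °C
Reagents that add atoms: none
Why: Evans alkylation; the chelated (Z)-sodium enolate is shielded on one face by the benzyl group of the auxiliary, and the bromide enters from the other face, which sets the new centre as (S). Alkylation of N-isovaleryl oxazolidinones with benzylic bromides is established.

Step 15
Reactants: 23 the alkylated imide
Product: 25 (S)-3-methyl-2-[(4-O-triflyl-lasiodiplodin-5-yl)methyl]butanoic acid, via peroxy acid 24 (not isolated)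
Conditions: LiOH, H2O2, THF/H2O (3:1), 0 °C; then aq. Na2SO3; aq. HCl
Reagents that add atoms: hydrogen peroxide, OO
Why: Hydroperoxide attacks the exocyclic imide carbonyl selectively even when it is α-branched, and sulfite reduces the peroxy acid. The carboxylate is not enolised, so the α-centre is safe; the hindered benzoate and the triflate are expected to survive at 0 °C.

Step 16
Reactants: 25 (S)-3-methyl-2-[(4-O-triflyl-lasiodiplodin-5-yl)methyl]butanoic acid
Product: 26 (3S,4S)-4-methyl-3-[(4-O-triflyl-lasiodiplodin-5-yl)methyl]dihydrofuran-2(3H)-one
Conditions: Mn(OTf)2 complex of (S,S)-1,1'-bis{[5-(triisopropylsilyl)pyridin-2-yl]methyl}-2,2'-bipyrrolidine (2 mol %), aq. H2O2 (2 equiv, syringe pump), (CF3)2CHOH, 0 °C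
Reagents that add atoms: none
Why: Proposed new method: the carboxylate of 25 binds the divalent manganese centre and assists O–O heterolysis of H2O2 to a high-valent oxo-manganese carboxylate, which abstracts a hydrogen atom from a γ-methyl group through a seven-membered transition state; rebound of the bound carboxylate onto the primary radical gives the lactone, the closest known reaction type being manganese-catalysed, carboxylate-directed γ-lactonisation of unactivated primary C–H bonds with H2O2, including desymmetrisation of geminal methyl groups in aliphatic acids. The one ring formed is the five-membered lactone, closed by bond formation between the carboxylate oxygen and the γ-carbon after the 1,7-hydrogen transfer. The new stereocentre is the former isopropyl carbon, which becomes (S) when the correct one of its two diastereotopic methyl groups is oxidised; the existing (S)-α-centre controls this, because its arylmethyl group prefers to lie trans to the spectator methyl in the lactone-like transition state, and the matched catalyst enantiomer reinforces it. The step needs site selectivity for the γ-methyl over the benzylic methylenes, the β-methine and the arene. The β-positions cannot reach the oxo ligand in the seven-membered geometry, and the triflate, the benzoate and hydrogen bonding of the fluorinated alcohol to the methoxy and carbonyl oxygens lower the electron density of the arene and the hydridic character of its benzylic C–H bonds. This competition has not been tested on an acid that carries an arene and benzylic hydrogens.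

Step 17
Reactants: 26 the triflate lactone
Product: 28 (3S,4S)-3-[(lasiodiplodin-5-yl)methyl]-4-methyldihydrofuran-2(3H)-one (free phenol), via seco acid 27 (not isolated)
Conditions: Et4NOH (aq., 4 equiv), 1,4-dioxane, rt; then 1 M HCl, rt
Reagents that add atoms: none
Why: Hydroxide attacks the sulfur of the aryl triflate and expels the phenoxide. The γ-lactone opens to a carboxylate, which cannot enolise, and closes again on acidification, so the α-centre is not at risk; the di-ortho-substituted macrolactone should resist hydroxide at room temperature.

Step 18
Reactants: 28 the phenol lactone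
Product: 30 lasiodiplactone A, via hydroxy ketone 29 (not isolated)
Conditions: MeLi (3 equiv), THF, −78 °C; AcOH quench; then PPTS (cat.), CH2Cl2, 4 Å MS, rt
Reagents that add atoms: methyllithium, [Li]C
Why: After deprotonating the phenol, MeLi adds once to the γ-lactone because the lithium hemiketal alkoxide is stable at −78 °C. Mild acid then generates the oxocarbenium ion, which the phenol captures in a six-membered ring closure. Only the cis-fused bicyclic ketal is accessible, so the ketal centre follows from the ring-fusion centre under thermodynamic control, with the ring methyl on the convex face.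

## Compound list

1 | methyl orsellinate | COC(=O)c1c(C)cc(O)cc1O | starting material
2 | methyl 4-(benzyloxy)-2-hydroxy-6-methylbenzoate | COC(=O)c1c(C)cc(OCc2ccccc2)cc1O | intermediate
3 | methyl 4-(benzyloxy)-2-methoxy-6-methylbenzoate | COC(=O)c1c(C)cc(OCc2ccccc2)cc1OC | intermediate
4 | allyl bromide | C=CCBr | starting material
5 | [5-(benzyloxy)-3-methoxy-2-(methoxycarbonyl)phenyl]methyllithium | [Li+].[CH2-]c1cc(OCc2ccccc2)cc(OC)c1C(=O)OC | intermediate
6 | methyl 4-(benzyloxy)-2-(but-3-en-1-yl)-6-methoxybenzoate | COC(=O)c1c(CCC=C)cc(OCc2ccccc2)cc1OC | intermediate
7 | 4-(benzyloxy)-2-(but-3-en-1-yl)-6-methoxybenzoic acid | OC(=O)c1c(CCC=C)cc(OCc2ccccc2)cc1OC | intermediate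
8 | (S)-propylene oxide | C[C@H]1CO1 | starting material
9 | but-3-en-1-ylmagnesium bromide | C=CCC[Mg]Br | starting material
10 | (S)-hept-6-en-2-ol | C[C@H](O)CCCC=C | intermediate
11 | (R)-hept-6-en-2-yl 4-(benzyloxy)-2-(but-3-en-1-yl)-6-methoxybenzoate | COc1cc(OCc2ccccc2)cc(CCC=C)c1C(=O)O[C@H](C)CCCC=C | intermediate
12 | 4-O-benzyl-didehydrolasiodiplodin (E/Z mixture) | COc1cc(OCc2ccccc2)cc2c1C(=O)O[C@H](C)CCCC=CCC2 | intermediate
13 | (R)-lasiodiplodin | COc1cc(O)cc2c1C(=O)O[C@H](C)CCCCCCC2 | intermediate
14 | 5-(hydroxymethyl)lasiodiplodin | COc1cc(O)c(CO)c2c1C(=O)O[C@H](C)CCCCCCC2 | intermediate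
15 | 5-formyllasiodiplodin | COc1cc(O)c(C=O)c2c1C(=O)O[C@H](C)CCCCCCC2 | intermediate
16 | 5-formyllasiodiplodin 4-O-triflate | COc1cc(OS(=O)(=O)C(F)(F)F)c(C=O)c2c1C(=O)O[C@H](C)CCCCCCC2 | intermediate
17 | 5-(hydroxymethyl)lasiodiplodin 4-O-triflate | COc1cc(OS(=O)(=O)C(F)(F)F)c(CO)c2c1C(=O)O[C@H](C)CCCCCCC2 | intermediate
18 | 5-(bromomethyl)lasiodiplodin 4-O-triflate | COc1cc(OS(=O)(=O)C(F)(F)F)c(CBr)c2c1C(=O)O[C@H](C)CCCCCCC2 | intermediate
19 | (S)-4-benzyloxazolidin-2-one | O=C1N[C@@H](Cc2ccccc2)CO1 | starting material
20 | 3-methylbutanoyl chloride | CC(C)CC(Cl)=O | starting material
21 | (S)-4-benzyl-3-(3-methylbutanoyl)oxazolidin-2-one | CC(C)CC(=O)N1[C@@H](Cc2ccccc2)COC1=O | intermediate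
22 | sodium (Z)-enolate of 21 | [Na+].CC(C)/C=C(\[O-])N1[C@@H](Cc2ccccc2)COC1=O | intermediate
23 | (S)-4-benzyl-3-{(S)-3-methyl-2-[(4-O-triflyl-lasiodiplodin-5-yl)methyl]butanoyl}oxazolidin-2-one | COc1cc(OS(=O)(=O)C(F)(F)F)c(C[C@H](C(=O)N3[C@@H](Cc4ccccc4)COC3=O)C(C)C)c2c1C(=O)O[C@H](C)CCCCCCC2 | intermediate
24 | (S)-3-methyl-2-[(4-O-triflyl-lasiodiplodin-5-yl)methyl]butaneperoxoic acid | COc1cc(OS(=O)(=O)C(F)(F)F)c(C[C@H](C(=O)OO)C(C)C)c2c1C(=O)O[C@H](C)CCCCCCC2 | intermediate
25 | (S)-3-methyl-2-[(4-O-triflyl-lasiodiplodin-5-yl)methyl]butanoic acid | COc1cc(OS(=O)(=O)C(F)(F)F)c(C[C@H](C(=O)O)C(C)C)c2c1C(=O)O[C@H](C)CCCCCCC2 | intermediate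
26 | (3S,4S)-4-methyl-3-[(4-O-triflyl-lasiodiplodin-5-yl)methyl]dihydrofuran-2(3H)-one | COc1cc(OS(=O)(=O)C(F)(F)F)c(C[C@H]3[C@H](C)COC3=O)c2c1C(=O)O[C@H](C)CCCCCCC2 | intermediate
27 | (2S,3S)-4-hydroxy-3-methyl-2-[(lasiodiplodin-5-yl)methyl]butanoic acid | COc1cc(O)c(C[C@H](C(=O)O)[C@H](C)CO)c2c1C(=O)O[C@H](C)CCCCCCC2 | intermediate
28 | (3S,4S)-3-[(lasiodiplodin-5-yl)methyl]-4-methyldihydrofuran-2(3H)-one | COc1cc(O)c(C[C@H]3[C@H](C)COC3=O)c2c1C(=O)O[C@H](C)CCCCCCC2 | intermediate
29 | (3S,4S)-5-hydroxy-4-methyl-3-[(lasiodiplodin-5-yl)methyl]pentan-2-one (open form of the methyl lactol) | COc1cc(O)c(C[C@H](C(C)=O)[C@H](C)CO)c2c1C(=O)O[C@H](C)CCCCCCC2 | intermediate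
30 | lasiodiplactone A | COc1cc2c(c3c1C(=O)O[C@H](C)CCCCCCC3)C[C@H]1[C@H](C)CO[C@@]1(C)O2 | target

## Step count and least certain steps

Total: 18 steps. Longest linear sequence: 16 steps (steps 1–4, 6–12 and 14–18). Steps 5 and 13 prepare alcohol 10 and imide 21.

**Step 16 (key step, new method).** The most likely failure is that the oxidant is consumed at the wrong site before the γ-methyl is reached. This could be electrophilic attack on the arene, including ipso attack at arene C5, which sits γ to the carboxyl, or hydrogen abstraction from a benzylic methylene. The second possibility is poor discrimination between the two diastereotopic methyl groups, which would give the cis-lactone as well. The fallback uses known chemistry, leaves the route at bromide 18 and returns at lactone 26. Commercial (S)-4-methyldihydrofuran-2(3H)-one (C[C@@H]1COC(=O)C1) is deprotonated with LiN(iPr)2 in THF/DMPU at −78 °C. The resulting lithium enolate of (S)-4-methyldihydrofuran-2(3H)-one F1 is alkylated by 18 anti to the ring methyl and gives 26 directly. Steps 13–16 are then not needed, but the methyl stereocentre is bought and not made.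

**Step 9.** The likely failure is poor regioselectivity between the two positions ortho to the phenol, because C3 is activated by both oxygens as well. The fallback leaves at 13 and returns at 16, and it changes the directing principle. Compound 13 is first converted with Tf2O and pyridine into lasiodiplodin 4-O-triflate F2, so the methoxy group is the only strong director left. Rieche formylation (Cl2CHOMe, TiCl4, CH2Cl2) should then go para to the methoxy group, at C5, and give 16.

**Step 15.** The likely failures are loss of the triflate by hydroperoxide attack at sulfur during the slow cleavage of a doubly α-branched imide, or competing opening of the oxazolidinone ring. The fallback leaves at 23 and returns at 25 without a nucleophilic oxygen reagent. LiBH4 (THF, 1 equiv MeOH, 0 °C) removes the auxiliary reductively and gives the alcohol (S)-3-methyl-2-[(4-O-triflyl-lasiodiplodin-5-yl)methyl]butan-1-ol F3. TEMPO with PhI(OAc)2 oxidises it to the aldehyde (S)-3-methyl-2-[(4-O-triflyl-lasiodiplodin-5-yl)methyl]butanal F4. Pinnick oxidation (NaClO2, NaH2PO4, 2-methylbut-2-ene) then gives 25.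

**Step 18.** The likely failure is over-addition: collapse of the tetrahedral intermediate to the ketone while MeLi is still present, giving a tertiary alcohol, or attack on the macrolactone by the excess reagent. The fallback leaves at 28 and returns at 29. Me(MeO)NH·HCl and AlMe3 in CH2Cl2 open the lactone to the Weinreb amide (2S,3S)-4-hydroxy-N-methoxy-N,3-dimethyl-2-[(lasiodiplodin-5-yl)methyl]butanamide F5. MeMgBr in THF at 0 °C stops at the chelated adduct and gives 29 on work-up, and the same acid treatment closes it to 30.

## Further compounds

F1 | step 16 | lithium enolate of (S)-4-methyldihydrofuran-2(3H)-one | [Li+].C[C@@H]1COC([O-])=C1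
F2 | step 9 | (R)-lasiodiplodin 4-O-triflate | COc1cc(OS(=O)(=O)C(F)(F)F)cc2c1C(=O)O[C@H](C)CCCCCCC2
F3 | step 15 | (S)-3-methyl-2-[(4-O-triflyl-lasiodiplodin-5-yl)methyl]butan-1-ol | COc1cc(OS(=O)(=O)C(F)(F)F)c(C[C@H](CO)C(C)C)c2c1C(=O)O[C@H](C)CCCCCCC2
F4 | step 15 | (S)-3-methyl-2-[(4-O-triflyl-lasiodiplodin-5-yl)methyl]butanal | COc1cc(OS(=O)(=O)C(F)(F)F)c(C[C@H](C=O)C(C)C)c2c1C(=O)O[C@H](C)CCCCCCC2
F5 | step 18 | (2S,3S)-4-hydroxy-N-methoxy-N,3-dimethyl-2-[(lasiodiplodin-5-yl)methyl]butanamide | COc1cc(O)c(C[C@H](C(=O)N(C)OC)[C@H](C)CO)c2c1C(=O)O[C@H](C)CCCCCCC2
A1 | alternative 1 | 6-[(R)-11-hydroxy-2,4-dioxododecyl]-2,2-dimethyl-4H-1,3-dioxin-4-one (diketo-dioxinone) | CC1(C)OC(=O)C=C(CC(=O)CC(=O)CCCCCCC[C@@H](C)O)O1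
A2 | alternative 1 | (R)-16-methyl-oxacyclohexadecane-2,4,6,8-tetraone (sixteen-membered triketo-lactone) | C[C@@H]1CCCCCCCC(=O)CC(=O)CC(=O)CC(=O)O1
A3 | alternative 1 | de-O-methyllasiodiplodin | Oc1cc(O)cc2c1C(=O)O[C@H](C)CCCCCCC2
A4 | alternative 2 | (R)-12-methyl-oxacyclododec-3-yn-2-one (twelve-membered ynolide) | C[C@@H]1CCCCCCCC#CC(=O)O1
A5 | alternative 2 | 1,5-dimethoxy-1,3-bis(trimethylsilyloxy)penta-1,3-diene (geometry not fixed) | COCC=C(O[Si](C)(C)C)C=C(OC)O[Si](C)(C)C
A6 | alternative 2 | de-O-methyllasiodiplodin bearing CH2OMe at arene C5 | Oc1cc(O)c(COC)c2c1C(=O)O[C@H](C)CCCCCCC2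
A7 | alternative 3 | thirteen-membered benzylic sulfone analogue of lasiodiplactone A (SO2 between the benzylic CH2 and the chain) | COc1cc2c(c3c1C(=O)O[C@H](C)CCCCCCS(=O)(=O)C3)C[C@H]1[C@H](C)CO[C@@]1(C)O2
A8 | alternative 3 | lasiodiplactone A with a benzylic C=C bond in the macrocycle (E/Z mixture) | COc1cc2c(c3c1C(=O)O[C@H](C)CCCCCC=C3)C[C@H]1[C@H](C)CO[C@@]1(C)O2
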